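**Retrosynthetic overview**

- Feature: C3 of ring C is a fully substituted carbon next to the C4 aryl ketone. It carries ring B, a hydroxyl oxygen and the oxygen-bearing methylene C2, which is the pattern a carbene carbon leaves after taking up an alcohol and formaldehyde.
- Key disconnection: C3–O and C2–C3 are made together, with C3 set, by enantioselective three-component trapping from diazoketone 12, 4-methoxybenzyl alcohol and formaldehyde. No ring closes in this step.
- Ring C is closed afterwards at O1–C8a by SNAr of the new primary alkoxide on the ring A fluoride. The PMB ether, then the MOM ether and the ketal, are removed last.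
- Diazoketone 12 comes by diazo transfer from deoxybenzoin 11. Ketone 11 is assembled from the tosylhydrazone of the ring B aldehyde and MOM-protected 2-fluoro-4-hydroxybenzaldehyde.
- Ring B comes from 2,3-dihydroxy-4-methoxybenzaldehyde by ketalisation, formyl-directed bromination and Stille prenylation. Rings A and B are bought as arenes, the protecting dioxole ring is made first and ring C last.

Key step: step 8

Assumption: the (R)-configured phosphoric acid is taken to deliver the (S)-carbinol; if the sense of induction proves opposite, its (S)-enantiomer is used.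

**Route**

Step 1
Reactants: 1 2,3-dihydroxy-4-methoxybenzaldehyde; 2 dichlorodiphenylmethane
Product: 3 7-methoxy-2,2-diphenyl-1,3-benzodioxole-4-carbaldehyde
Conditions: Ph2O, 170 °C, N2 stream
Reagents that add atoms: none
Why: Catechol ketalisation with a gem-dichloride (double O-alkylation driven by loss of HCl) engages the only vicinal diol and should leave the aldehyde and the aryl methyl ether untouched.

Step 2
Reactants: 3 7-methoxy-2,2-diphenyl-1,3-benzodioxole-4-carbaldehyde
Product: 4 6-bromo-7-methoxy-2,2-diphenyl-1,3-benzodioxole-4-carbaldehyde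
Conditions: NBS, DMF, 0 °C to rt
Reagents that add atoms: N-bromosuccinimide, O=C1CCC(=O)N1Br
Why: Electrophilic aromatic bromination should go to C6, which is ortho to OMe, para to ketal oxygen O3 and meta to the formyl group, whereas C5 is ortho to the deactivating formyl group (the pattern of 5-bromination of 2,3,4-trialkoxybenzaldehydes).

Step 3
Reactants: 4 6-bromo-7-methoxy-2,2-diphenyl-1,3-benzodioxole-4-carbaldehyde; 5 tributyl(3-methylbut-2-en-1-yl)stannane
Product: 6 7-methoxy-6-(3-methylbut-2-en-1-yl)-2,2-diphenyl-1,3-benzodioxole-4-carbaldehyde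
Conditions: Pd(PPh3)4 (5 mol %), DMF, 90 °C
Reagents that add atoms: none
Why: Stille coupling of the aryl bromide with the allylic stannane should give the linear prenyl arene by reductive elimination at the unsubstituted allyl terminus, and the stannane, unlike prenyl boron or zinc reagents, does not add to the aldehyde.

Step 4
Reactants: 6 7-methoxy-6-(3-methylbut-2-en-1-yl)-2,2-diphenyl-1,3-benzodioxole-4-carbaldehyde
Product: 7 N'-[(E)-[7-methoxy-6-(3-methylbut-2-en-1-yl)-2,2-diphenyl-1,3-benzodioxol-4-yl]methylidene]-4-methylbenzenesulfonohydrazide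
Conditions: TsNHNH2, MeOH, rt
Reagents that add atoms: 4-methylbenzenesulfonohydrazide, Cc1ccc(cc1)S(=O)(=O)NN
Why: Condensation of the aldehyde with tosylhydrazide should give the crystalline (E)-N-tosylhydrazone, the stable precursor of the aryldiazomethane.

Step 5
Reactants: 8 2-fluoro-4-hydroxybenzaldehyde
Product: 9 2-fluoro-4-(methoxymethoxy)benzaldehyde
Conditions: MOMCl, i-Pr2NEt, CH2Cl2, 0 °C to rt
Reagents that add atoms: chloromethyl methyl ether, COCCl
Why: Williamson-type O-alkylation of the acidic phenol; the MOM ether has no free O–H, tolerates the bases of steps 6, 7 and 9 and sits far from the carbene of step 8.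

Step 6
Reactants: 7 N'-[(E)-[7-methoxy-6-(3-methylbut-2-en-1-yl)-2,2-diphenyl-1,3-benzodioxol-4-yl]methylidene]-4-methylbenzenesulfonohydrazide; 9 2-fluoro-4-(methoxymethoxy)benzaldehyde
Product: 11 1-[2-fluoro-4-(methoxymethoxy)phenyl]-2-[7-methoxy-6-(3-methylbut-2-en-1-yl)-2,2-diphenyl-1,3-benzodioxol-4-yl]ethan-1-one, via aryldiazomethane 10 (not isolated)
Conditions: K2CO3, 1,4-dioxane, 110 °C
Reagents that add atoms: none
Why: Bamford–Stevens fragmentation of the hydrazone salt gives the electron-rich aryldiazomethane, which adds to the fluorine-activated aldehyde and loses N2 with a 1,2-hydride shift (diazo homologation of an aldehyde, a formal formyl C–H insertion) to give the benzyl aryl ketone; carbonate in dioxane should not displace the fluoride.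

Step 7
Reactants: 11 1-[2-fluoro-4-(methoxymethoxy)phenyl]-2-[7-methoxy-6-(3-methylbut-2-en-1-yl)-2,2-diphenyl-1,3-benzodioxol-4-yl]ethan-1-one
Product: 12 2-diazo-1-[2-fluoro-4-(methoxymethoxy)phenyl]-2-[7-methoxy-6-(3-methylbut-2-en-1-yl)-2,2-diphenyl-1,3-benzodioxol-4-yl]ethan-1-one
Conditions: p-ABSA, DBU, MeCN, 0 °C to rt
Reagents that add atoms: 4-acetamidobenzenesulfonyl azide, CC(=O)Nc1ccc(cc1)S(=O)(=O)N=[N+]=[N-]
Why: Regitz diazo transfer to the doubly activated methylene (alpha to the ketone and benzylic to ring B) is the standard entry to alpha-aryl-alpha-diazo ketones.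

Step 8
Reactants: 12 2-diazo-1-[2-fluoro-4-(methoxymethoxy)phenyl]-2-[7-methoxy-6-(3-methylbut-2-en-1-yl)-2,2-diphenyl-1,3-benzodioxol-4-yl]ethan-1-one; 13 4-methoxybenzyl alcohol; 14 formaldehyde (monomeric, THF solution from cracked paraformaldehyde)
Product: 16 (S)-1-[2-fluoro-4-(methoxymethoxy)phenyl]-3-hydroxy-2-[(4-methoxybenzyl)oxy]-2-[7-methoxy-6-(3-methylbut-2-en-1-yl)-2,2-diphenyl-1,3-benzodioxol-4-yl]propan-1-one, via alkoxy enol 15 (not isolated)
Conditions: Rh2(OAc)4 (2 mol %), (R)-3,3'-bis(2,4,6-triisopropylphenyl)-1,1'-binaphthyl-2,2'-diyl hydrogen phosphate (10 mol %), 13 (1.5 equiv), 14 (5 equiv), 4 Å MS, CH2Cl2, −20 °C, 12 added over 2 h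
Reagents that add atoms: none
Why: Proposed new method: Rh2(OAc)4, a divalent rhodium carboxylate, takes N2 from 12 to give an electrophilic aryl/acyl carbene at C3; alcohol 13 adds to it (C3–O) and the oxonium ylide relaxes to enol 15, which the chiral phosphate holds by its enol O–H while also activating formaldehyde, so that an aldol-type addition forms C2–C3 before the 1,2-proton shift to the plain O–H insertion product. The closest known reaction type is the Rh2(OAc)4/chiral phosphoric acid three-component trapping of alcohol-derived oxonium ylides of aryldiazoacetates with aldehydes and imines; an alpha-aryl-alpha-diazo aryl ketone with formaldehyde as acceptor has not been shown. No ring is closed; two skeletal bonds (C3–O and C2–C3) are made. C3 is set under catalyst control, because 12 and 15 are achiral and the hydrogen-bonded enol–phosphate–formaldehyde array exposes one enol face. The step needs trapping to outrun the proton shift, which the high electrophilicity and excess of monomeric formaldehyde, the slow addition of 12 and the low temperature should secure. It also needs the carbene to meet only the alcohol, which the substrate secures: the diphenylmethylene ketal offers no C–H next to oxygen for 1,5-insertion, fluorine in place of the ring A ortho oxygen excludes an intramolecular oxonium ylide, and the prenyl alkene is meta to the carbene carbon and out of reach.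

Step 9
Reactants: 16 (S)-1-[2-fluoro-4-(methoxymethoxy)phenyl]-3-hydroxy-2-[(4-methoxybenzyl)oxy]-2-[7-methoxy-6-(3-methylbut-2-en-1-yl)-2,2-diphenyl-1,3-benzodioxol-4-yl]propan-1-one
Product: 17 (S)-3-[(4-methoxybenzyl)oxy]-7-(methoxymethoxy)-3-[7-methoxy-6-(3-methylbut-2-en-1-yl)-2,2-diphenyl-1,3-benzodioxol-4-yl]chroman-4-one
Conditions: Cs2CO3, DMF, rt to 40 °C
Reagents that add atoms: none
Why: Intramolecular SNAr (6-exo attack of the primary alkoxide on the fluoride ortho to the C4 ketone) forms O1–C8a and ring C; C3 is fully substituted and no bond to it is broken, and the weak carbonate base in a dipolar aprotic solvent should favour cyclisation over retro-aldol loss of formaldehyde.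

Step 10
Reactants: 17 (S)-3-[(4-methoxybenzyl)oxy]-7-(methoxymethoxy)-3-[7-methoxy-6-(3-methylbut-2-en-1-yl)-2,2-diphenyl-1,3-benzodioxol-4-yl]chroman-4-one
Product: 18 (S)-3-hydroxy-7-(methoxymethoxy)-3-[7-methoxy-6-(3-methylbut-2-en-1-yl)-2,2-diphenyl-1,3-benzodioxol-4-yl]chroman-4-one
Conditions: DDQ (1.2 equiv), CH2Cl2/pH 7 phosphate buffer (10:1), 0 °C
Reagents that add atoms: none
Why: Oxidative cleavage of the 4-methoxybenzyl ether by DDQ (hydride abstraction at the PMB benzylic C–H, then hydrolysis of the oxocarbenium ion) frees the C3 hydroxyl without acid; at 0 °C with a small excess of oxidant this should be faster than oxidation at the benzylic-allylic CH2 of the prenyl group, and C3 is not involved.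

Step 11
Reactants: 18 (S)-3-hydroxy-7-(methoxymethoxy)-3-[7-methoxy-6-(3-methylbut-2-en-1-yl)-2,2-diphenyl-1,3-benzodioxol-4-yl]chroman-4-one
Product: 19 (S)-3-[2,3-dihydroxy-4-methoxy-5-(3-methylbut-2-en-1-yl)phenyl]-3,7-dihydroxychroman-4-one (CNP0275486.1)
Conditions: 3 M HCl (aq.), MeOH/THF, 45 °C
Reagents that add atoms: none
Why: Acid-catalysed cleavage of the two acetal-type groups (MOM ether and diphenylmethylene ketal) releases the three phenols; the C3 carbinol should hold because ionisation next to the C4 carbonyl is disfavoured, and the prenyl group has no ortho hydroxyl to cyclise onto.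

**Compound list**

1 | 2,3-dihydroxy-4-methoxybenzaldehyde | COc1ccc(C=O)c(O)c1O | starting material
2 | dichlorodiphenylmethane | ClC(Cl)(c1ccccc1)c1ccccc1 | starting material
3 | 7-methoxy-2,2-diphenyl-1,3-benzodioxole-4-carbaldehyde | COc1ccc(C=O)c2OC(c3ccccc3)(c3ccccc3)Oc12 | intermediate
4 | 6-bromo-7-methoxy-2,2-diphenyl-1,3-benzodioxole-4-carbaldehyde | COc1c(Br)cc(C=O)c2OC(c3ccccc3)(c3ccccc3)Oc12 | intermediate
5 | tributyl(3-methylbut-2-en-1-yl)stannane | CCCC[Sn](CCCC)(CCCC)CC=C(C)C | starting material
6 | 7-methoxy-6-(3-methylbut-2-en-1-yl)-2,2-diphenyl-1,3-benzodioxole-4-carbaldehyde | COc1c(CC=C(C)C)cc(C=O)c2OC(c3ccccc3)(c3ccccc3)Oc12 | intermediate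
7 | (E)-N-tosylhydrazone of aldehyde 6 | COc1c(CC=C(C)C)cc(/C=N/NS(=O)(=O)c3ccc(C)cc3)c2OC(c3ccccc3)(c3ccccc3)Oc12 | intermediate
8 | 2-fluoro-4-hydroxybenzaldehyde | O=Cc1ccc(O)cc1F | starting material
9 | 2-fluoro-4-(methoxymethoxy)benzaldehyde | COCOc1ccc(C=O)c(F)c1 | intermediate
10 | 4-(diazomethyl)-7-methoxy-6-(3-methylbut-2-en-1-yl)-2,2-diphenyl-1,3-benzodioxole (not isolated) | COc1c(CC=C(C)C)cc(C=[N+]=[N-])c2OC(c3ccccc3)(c3ccccc3)Oc12 | intermediate
11 | 1-[2-fluoro-4-(methoxymethoxy)phenyl]-2-[7-methoxy-6-(3-methylbut-2-en-1-yl)-2,2-diphenyl-1,3-benzodioxol-4-yl]ethan-1-one | COc1c(CC=C(C)C)cc(CC(=O)c3ccc(OCOC)cc3F)c2OC(c3ccccc3)(c3ccccc3)Oc12 | intermediate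
12 | 2-diazo-1-[2-fluoro-4-(methoxymethoxy)phenyl]-2-[7-methoxy-6-(3-methylbut-2-en-1-yl)-2,2-diphenyl-1,3-benzodioxol-4-yl]ethan-1-one | COc1c(CC=C(C)C)cc(C(=[N+]=[N-])C(=O)c3ccc(OCOC)cc3F)c2OC(c3ccccc3)(c3ccccc3)Oc12 | intermediate
13 | 4-methoxybenzyl alcohol | COc1ccc(CO)cc1 | starting material
14 | formaldehyde | C=O | starting material
15 | 1-[2-fluoro-4-(methoxymethoxy)phenyl]-2-[(4-methoxybenzyl)oxy]-2-[7-methoxy-6-(3-methylbut-2-en-1-yl)-2,2-diphenyl-1,3-benzodioxol-4-yl]ethen-1-ol (enol, geometry not defined, not isolated) | COc1c(CC=C(C)C)cc(C(OCc3ccc(OC)cc3)=C(O)c3ccc(OCOC)cc3F)c2OC(c3ccccc3)(c3ccccc3)Oc12 | intermediate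
16 | (S)-1-[2-fluoro-4-(methoxymethoxy)phenyl]-3-hydroxy-2-[(4-methoxybenzyl)oxy]-2-[7-methoxy-6-(3-methylbut-2-en-1-yl)-2,2-diphenyl-1,3-benzodioxol-4-yl]propan-1-one | COc1c(CC=C(C)C)cc([C@](OCc3ccc(OC)cc3)(CO)C(=O)c3ccc(OCOC)cc3F)c2OC(c3ccccc3)(c3ccccc3)Oc12 | intermediate
17 | (S)-3-[(4-methoxybenzyl)oxy]-7-(methoxymethoxy)-3-[7-methoxy-6-(3-methylbut-2-en-1-yl)-2,2-diphenyl-1,3-benzodioxol-4-yl]chroman-4-one | COc1c(CC=C(C)C)cc([C@]2(OCc3ccc(OC)cc3)COc3cc(OCOC)ccc3C2=O)c2OC(c3ccccc3)(c3ccccc3)Oc12 | intermediate
18 | (S)-3-hydroxy-7-(methoxymethoxy)-3-[7-methoxy-6-(3-methylbut-2-en-1-yl)-2,2-diphenyl-1,3-benzodioxol-4-yl]chroman-4-one | COc1c(CC=C(C)C)cc([C@]2(O)COc3cc(OCOC)ccc3C2=O)c2OC(c3ccccc3)(c3ccccc3)Oc12 | intermediate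
19 | (S)-3-[2,3-dihydroxy-4-methoxy-5-(3-methylbut-2-en-1-yl)phenyl]-3,7-dihydroxychroman-4-one | COc1c(CC=C(C)C)cc([C@]2(O)COc3cc(O)ccc3C2=O)c(O)c1O | target

**Step count**

Total: 11 steps. Longest linear sequence: 10 steps (steps 1 to 4 and 6 to 11, from 1); step 5 is the one-step side branch for ring A.

**Steps most likely to fail**

1. Step 8 (proposed new method). The enol may undergo the 1,2-proton shift to the simple O–H insertion product faster than it is captured by formaldehyde. Facial selectivity may also be poor with so small an electrophile, and formaldehyde may oligomerise under the acid. The fallback uses known chemistry, sets out from 11 and returns at 18. Ketone 11 is treated with paraformaldehyde and K2CO3 in DMF at 50 °C. Base-mediated hydroxymethylation gives the racemic 3-hydroxy-2-aryl-propan-1-one F1, whose alkoxide displaces the fluoride in the same flask to give the racemic isoflavanone F2. The potassium enolate of F2 (KN(SiMe3)2, THF, −78 °C) is then hydroxylated with the appropriate enantiomer of (8,8-dichlorocamphorylsulfonyl)oxaziridine. This reagent-controlled asymmetric enolate hydroxylation should give 18 directly and makes steps 7 to 10 unnecessary.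

2. Step 9. The beta-alkoxide may lose formaldehyde by retro-aldol cleavage in competition with fluoride displacement, which would lower the enantiomeric purity through re-addition or give the deformylated alpha-alkoxy ketone. The fallback sets out from 16 and returns at 17, and reverses the polarity of the ring closure so that no alkoxide is formed at the hydroxymethyl group. Alcohol 16 is converted with MsCl and Et3N in CH2Cl2 at 0 °C to the mesylate F3. Acetohydroxamic acid and K2CO3 in DMSO at 80 °C (SNAr hydroxylation by a hydroxide surrogate) then replace the fluoride to give the ortho-hydroxy ketone F4 as its phenoxide. This should close ring C in the same flask by 6-exo-tet O-alkylation at the primary mesylate to give 17, with C3 untouched.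

3. Step 11. The acid needed for the diphenylmethylene ketal may cause ionisation at C3 with dehydration towards the isoflavone, or addition of HCl or methanol to the prenyl alkene, or the ketal may cleave only partly. The fallback sets out from 18 and returns at 19, and replaces hydrolysis of the ketal by reductive cleavage. Transfer hydrogenolysis (Pd/C, 1,4-cyclohexadiene, EtOH, rt), conditions under which trisubstituted alkenes are normally spared, should remove the ketal as diphenylmethane and give the catechol F5. The remaining MOM ether is then taken off at 0 °C with ZnBr2 and n-PrSH in CH2Cl2 (Lewis acid and soft nucleophile) to give 19.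

**Further compounds**

F1 | step 8 | racemic 1-[2-fluoro-4-(methoxymethoxy)phenyl]-3-hydroxy-2-[7-methoxy-6-(3-methylbut-2-en-1-yl)-2,2-diphenyl-1,3-benzodioxol-4-yl]propan-1-one | COc1c(CC=C(C)C)cc(C(CO)C(=O)c3ccc(OCOC)cc3F)c2OC(c3ccccc3)(c3ccccc3)Oc12
F2 | step 8 | racemic 7-(methoxymethoxy)-3-[7-methoxy-6-(3-methylbut-2-en-1-yl)-2,2-diphenyl-1,3-benzodioxol-4-yl]chroman-4-one | COc1c(CC=C(C)C)cc(C2COc3cc(OCOC)ccc3C2=O)c2OC(c3ccccc3)(c3ccccc3)Oc12
F3 | step 9 | (S)-3-[2-fluoro-4-(methoxymethoxy)phenyl]-2-[(4-methoxybenzyl)oxy]-2-[7-methoxy-6-(3-methylbut-2-en-1-yl)-2,2-diphenyl-1,3-benzodioxol-4-yl]-3-oxopropyl methanesulfonate | COc1c(CC=C(C)C)cc([C@](OCc3ccc(OC)cc3)(COS(C)(=O)=O)C(=O)c3ccc(OCOC)cc3F)c2OC(c3ccccc3)(c3ccccc3)Oc12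
F4 | step 9 | (S)-3-[2-hydroxy-4-(methoxymethoxy)phenyl]-2-[(4-methoxybenzyl)oxy]-2-[7-methoxy-6-(3-methylbut-2-en-1-yl)-2,2-diphenyl-1,3-benzodioxol-4-yl]-3-oxopropyl methanesulfonate | COc1c(CC=C(C)C)cc([C@](OCc3ccc(OC)cc3)(COS(C)(=O)=O)C(=O)c3ccc(OCOC)cc3O)c2OC(c3ccccc3)(c3ccccc3)Oc12
F5 | step 11 | (S)-3-[2,3-dihydroxy-4-methoxy-5-(3-methylbut-2-en-1-yl)phenyl]-3-hydroxy-7-(methoxymethoxy)chroman-4-one | COc1c(CC=C(C)C)cc([C@]2(O)COc3cc(OCOC)ccc3C2=O)c(O)c1O
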